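## Compound numbers and locants

Numbers follow the order of first appearance in the steps: 1 (S)-limonene, 2 limonene 1,2-oxide, 3 diol (in the flask), 4 keto-aldehyde, 5 aldol adduct (in the flask), 6 cyclopentene carbaldehyde, 7 epoxy aldehyde, 8 β-hydroxy aldehyde as formed, 9 its trans epimer (in the flask), 10 diol, 11 iodide, 12 dimethyl malonate, 13 alkylated malonate, 14 bridged lactone ester, 15 6-methylheptane-2,4-dione, 16 open-chain triketo ester (in the flask), 17 des-prenyl spiro acyl-trione, 18 prenyl bromide, 19 target.

The hydrindane carries indane locants (C1, C2, C3, C3a, C4, C5, C6, C7, C7a), and these are kept for the same atoms in the monocyclic intermediates. Ring A is primed: C1' (C=O), C2' (diprenyl carbon), C3' (enol carbon), C4' (acyl-bearing carbon), C5' (C=O), with C6 as the spiro atom. The β face is the face of the C3a hydrogen and the α face that of the C7a hydrogen.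

## Analysis of the target

Target 19 has three rings. Ring A is an enolised 4-acyl-2,2-diprenylcyclohexane-1,3,5-trione (acyl = 3-methylbutanoyl), and rings B (six-membered) and C (five-membered) form a trans-fused hydrindane that shares the spiro atom C6 with ring A. There are five stereocentres: C3a and C7a (hydrogens trans), the tertiary methyl carbinols C1 (OH β) and C4 (OH α, axial on ring B), and C6, whose C1' carbonyl lies on the α face, 1,3-diaxial to the C4 hydroxyl. C6 is stereogenic only because its two acyl substituents differ two atoms further on (C2' against C4'), so it is the centre that is hardest to address directly. The sensitive groups are the two tertiary alcohols (elimination under acid), the enolised β-triketone (retro-Claisen cleavage, O- against C-alkylation) and the prenyl alkenes (oxidants, acid, radicals), so the prenyl groups belong at the end. The difficulty is that a quaternary spiro carbon, two tertiary carbinols and a trans ring fusion sit on contiguous carbons with few functional handles. The strategy rests on ring C: C1 with its methyl, C2, C3, C3a, C7a, the exocyclic carbon C7 on C7a and the three-carbon unit on C3a (C4, its methyl, C5) are the ten carbons of limonene 1 after contraction of its six-membered ring, and C3a is the limonene stereocentre.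

## Retrosynthetic reasoning

**19 ⇒ 17 + 18.** The two C2'–prenyl bonds are cut first. C2' is the only ring A carbon with two hydrogens and lies between C1' and C3', so it is the nucleophilic carbon of the dianion of 17. Removing the prenyl groups here keeps two trisubstituted alkenes out of every oxidative and radical step. The forward reaction must alkylate carbon twice in preference to oxygen.

**17 ⇒ 14 + 15 (through 16).** Ring A is cut at C1'–C2' and C4'–C5', the two ring bonds beyond the carbonyls on C6. This leaves both acyl carbons on C6 and turns the rest of ring A, with its side chain, into the eight-carbon diketone 15. The two acyl groups on C6 are made different by tying one of them to the C4 oxygen as a lactone, which gives 14. The forward reaction must send the terminal carbon of the dianion of 15 to the lactone carbonyl and its central carbon to the methyl ester, since that order fixes the configuration of C6.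

**14 ⇒ 13.** The C5–C6 bond and the C4–O lactone bond are cut together. Both form when a malonyl radical at C6 adds to the terminal carbon of the isopropenyl group and the oxidised C4 centre is captured by an ester. Cutting here closes ring B on a preformed ring C, and the trans relation of C3a and C7a then dictates C4 and C6, because only the axial ester of the chair can reach C4. The forward reaction needs 6-endo closure and oxidation of the tertiary radical.

**13 ⇒ 11 + 12, and 11 ⇒ 10.** The C6–C7 bond is cut to give malonate 12 as nucleophile and C7 as electrophile. A condensation of aldehyde 9 with 12 would be shorter on paper. However, 9 is an aldol, and any amine or Lewis acid able to condense it with 12 would first dehydrate it back to 6, which is exactly the fate of 5 in step 3. The aldehyde is therefore reduced to diol 10 and its primary hydroxyl is turned into the iodide 11.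

**10 ⇒ 9 ⇒ 8 ⇒ 7 ⇒ 6.** The C1–O and C7a–H bonds are traced back to the C1=C7a alkene of 6 through epoxide 7. The formyl group polarises this alkene, so a peroxide nucleophile can be delivered to C1 without touching the isopropenyl group. The same formyl group later directs a one-electron reductant to the C7a–O bond alone. C1 is thus set by the face of epoxidation (anti to the isopropenyl group). C7a is α to the aldehyde and is set by equilibration to the epimer in which the formyl group is trans to both the isopropenyl group and the C1 methyl.

**6 ⇒ 4.** The C1=C7a bond is cut, which opens ring C to the 1,6-keto-aldehyde 4. This is the point at which the limonene ring loses one ring carbon. The forward reaction is an intramolecular aldol condensation in which the aldehyde α-carbon, not a ketone α-carbon, must be the nucleophile.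

**4 ⇒ 3 ⇒ 2 ⇒ 1.** The two carbonyls of 4 come from oxidative cleavage of the ring alkene of 1, by way of epoxide 2 and diol 3. The trisubstituted ring alkene is addressed in preference to the isopropenyl group because it is the more electron-rich of the two.

## Alternatives that were turned down

**Alternative 1: ring A closed onto a lactone-differentiated spiro carbon as the central step.**
- Disconnection: ring A at C1'–C2' and C4'–C5', back to the bridged lactone methyl ester A2 and 6-methylheptane-2,4-dione A3.
- Forward key step: the dianion of A3 opens the lactone of A2 with its terminal carbon, then its central carbon condenses with the methyl ester, to give the des-prenyl spiro acyl-trione A1.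
- For: the lactone makes the two acyl groups on C6 chemically different, so the spiro centre follows from which carbonyl reacts first. One operation makes two C–C bonds and the whole acyl-trione.
- Against: as a plan it says how ring A is finished but not where A2 comes from. A2 already holds C1, C3a, C4 and C7a and both tertiary carbinols, so the harder half of the molecule stays open. The weight of the plan also falls on a late step run on the most valuable intermediate.
- Comparison: on the question of C6 this idea is as strong as anything available, and the chosen route uses this very condensation as its step 10 (A2 is 14, A1 is 17). The chosen strategy adds what Alternative 1 leaves open, namely a chiral-pool origin of ring C with C3a fixed. It also places the strategic step early, on cheap material.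

**Alternative 2: Pauson–Khand closure of rings B and C.**
- Disconnection: C3a–C7a, C1–C2 and C2–C3 together, back to the acyclic enyne A5, a malonate with a but-2-ynyl arm and a 2-methyl-2-(triethylsilyloxy)but-3-enyl arm.
- Forward key step: octacarbonyldicobalt A6, Co2(CO)8, complexes the alkyne and joins alkyne, vinyl group and one carbonyl ligand to the bicyclic enone diester A4.
- For: three C–C bonds and two rings in one step from an easily assembled chain. The gem-diester favours cyclisation, and C6 arrives as a symmetrical malonate carbon.
- Against: A4 has oxygen at C2, where 19 has none, and a C1=C7a enone where 19 needs a C1 carbinol and a C7a hydrogen trans to the C3a hydrogen. Correcting this means chemistry at a tetrasubstituted enone plus deoxygenation of C2, roughly five or six steps that form no skeletal bond. The C4 carbinol must be made enantioselectively beforehand, and its methyl and silyloxy groups are too alike to promise a clean relay to C3a. A5 is also a 1,7-enyne, which cyclises to the six-membered ring more reluctantly than a 1,6-enyne does to a five-membered ring.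
- Comparison: on bonds per step (three against one) and on convergence this route is clearly stronger. The chosen strategy offers the correct oxidation pattern instead: 6 has every ring C carbon in place, oxygen enters only where 19 has it, and C3a is purchased rather than induced.

**Alternative 3: conjugate addition and Michael trapping on cyclopentenone.**
- Disconnection: C3a–C4 and C7–C7a, with ring C taken as cyclopent-2-en-1-one A8, the isopropenyl unit from isopropenylmagnesium bromide A9 and the C7/C6 arm from dimethyl methylidenemalonate A10.
- Forward key step: under a chiral catalyst made from CuBr·SMe2 A11 and a ferrocenyl diphosphine, A9 adds to C3a of A8, and the magnesium enolate adds through C7a to A10, giving the trans-disubstituted cyclopentanone A7. No ring closes.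
- For: two C–C bonds and two stereocentres in one flask from three commodity chemicals. The malonate arm arrives in its final form, and C7a is α to a ketone and equilibrates safely to trans. One methyl-metal addition to the C1 ketone, anti to the neighbouring C7 arm, would give 13, in about three steps where the chosen route needs eight.
- Against: the small, flat five-membered enone gives a chiral catalyst little to distinguish its faces, and an alkenyl Grignard reagent is an unusual partner, so the enantiopurity of C3a, from which all other centres descend, is in doubt. A10 polymerises readily under anionic conditions. The methyl addition must be run on a substrate with an acidic malonate hydrogen and an enolisable ketone, and the new alkoxide, cis to the arm, can lactonise onto an ester.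
- Comparison: this route is shorter by about five steps, and that advantage is real. The chosen strategy offers in its place a purchased absolute configuration (C3a from 1), a C1 methyl already in place, and a key step that is a known reaction type on the actual substrate.

Key step: step 3

## Remarks on the chemistry (assumptions)

- 16, 17 and 19 are each drawn as one tautomer. The tautomers of the β-triketone interconvert and are treated as one compound.
- Step 5 may give either C7a epimer, so 8 is written without configuration at C7a. The centre is settled in step 6.

## Route

Step 1
Reactants: 1 (S)-(−)-limonene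
Product: 2 (4S)-limonene 1,2-oxide (cis/trans mixture of epoxides)
Conditions: mCPBA (1.0 equiv), CH2Cl2, 0 °C
Reagents that add atoms: mCPBA (3-chloroperoxybenzoic acid), OOC(=O)c1cccc(Cl)c1
Why: Prilezhaev epoxidation; the trisubstituted ring alkene is more electron-rich than the 1,1-disubstituted isopropenyl alkene and should react first with one equivalent of peracid at 0 °C; the epoxide diastereomers need not be separated because both epoxide carbons become carbonyl carbons in step 2.

Step 2
Reactants: 2 (4S)-limonene 1,2-oxide
Product: 4 (3S)-6-oxo-3-(prop-1-en-2-yl)heptanal, via limonene-1,2-diol 3 (not isolated)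
Conditions: H5IO6 (1.1 equiv), THF/H2O, 0 °C → rt
Reagents that add atoms: water, O
Why: Acid-mediated anti opening of the epoxide by water gives diol 3, which periodic acid cleaves at once (Malaprade glycol cleavage) to the methyl ketone and the aldehyde; the isopropenyl group is inert and the stereocentre is not α to either carbonyl, so it cannot epimerise.

Step 3
Reactants: 4 (3S)-6-oxo-3-(prop-1-en-2-yl)heptanal
Product: 6 (5R)-2-methyl-5-(prop-1-en-2-yl)cyclopent-1-ene-1-carbaldehyde, via aldol adduct 5 (not isolated)
Conditions: piperidine (0.3 equiv), AcOH (0.3 equiv), PhH, reflux (Dean–Stark)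
Reagents that add atoms: none
Why: Piperidinium acetate converts the aldehyde of 4, which condenses with a secondary amine far faster than the methyl ketone, into its enamine, whose nucleophilic carbon is C7a. This carbon adds to the ketone carbon C1 in a 5-exo-trig closure (enamine double bond exocyclic to the new ring), forming the C1–C7a bond and ring C as aldol 5 or its iminium form. Acid-assisted loss of water through the iminium/dienamine and hydrolysis then release the conjugated enal 6 and the amine, and removal of water makes the sequence irreversible. The closest known reaction type is the amine-catalysed intramolecular aldol condensation of 1,6-keto-aldehydes to 2-alkylcyclopent-1-ene-1-carbaldehydes, which is established for this keto-aldehyde. The selectivity needed is regiochemical: a ketone enolate could instead attack the aldehyde through its methylene (giving a 1-acetylcyclopentene) or its methyl (giving a seven-membered ring), and enamine activation of the aldehyde in place of base-mediated ketone enolisation is what secures the wanted closure. No stereocentre is formed, and C3a is neither α to a carbonyl in 4 nor a vinylogously acidic position in 6, so its configuration should be retained. The product holds all ten terpene carbons, with the former ring carbon now the formyl carbon C7 and the C1=C7a alkene ready to receive the C1 oxygen and the C7a hydrogen.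

Step 4
Reactants: 6 (5R)-2-methyl-5-(prop-1-en-2-yl)cyclopent-1-ene-1-carbaldehyde
Product: 7 (1R,2R,5S)-5-methyl-2-(prop-1-en-2-yl)-6-oxabicyclo[3.1.0]hexane-1-carbaldehyde (epoxide oxygen anti to the isopropenyl group)
Conditions: 30% aq. H2O2 (3 equiv), NaOH (0.3 equiv), MeOH, 0 °C
Reagents that add atoms: hydrogen peroxide, OO
Why: Weitz–Scheffer nucleophilic epoxidation: hydroperoxide adds to the β-carbon C1 of the enal and the enolate closes onto oxygen, so only the electron-poor alkene reacts and the isopropenyl group survives; C1 and C7a are set together, and the oxygen should enter on the β face because the isopropenyl group on the adjacent C3a, held pseudoaxial by allylic strain with the formyl group, covers the α face.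

Step 5
Reactants: 7 (1R,2R,5S)-5-methyl-2-(prop-1-en-2-yl)-6-oxabicyclo[3.1.0]hexane-1-carbaldehyde
Product: 8 (2S,5S)-2-hydroxy-2-methyl-5-(prop-1-en-2-yl)cyclopentane-1-carbaldehyde (epimers at the formyl-bearing carbon C7a)
Conditions: SmI2 (2.2 equiv, 0.1 M in THF), MeOH (5 equiv), THF, −90 °C; pH 7 buffer
Reagents that add atoms: none
Why: Reductive Cα–O cleavage of an α,β-epoxy carbonyl compound by divalent samarium: electron transfer gives a ketyl, the C7a–O bond breaks, a second electron gives the samarium enolate and MeOH protonates it; the C1–O bond is untouched, so C1 keeps the configuration from step 4, while the protonation at C7a need not be selective because that centre is equilibrated in step 6; the saturated product aldehyde should be reduced much more slowly than the α-oxygenated starting aldehyde at −90 °C.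

Step 6
Reactants: 8 (2S,5S)-2-hydroxy-2-methyl-5-(prop-1-en-2-yl)cyclopentane-1-carbaldehyde
Product: 10 (1S,2S,3S)-2-(hydroxymethyl)-1-methyl-3-(prop-1-en-2-yl)cyclopentan-1-ol, via trans-hydroxy aldehyde 9 (not isolated)
Conditions: K2CO3 (0.3 equiv), MeOH, 0 °C; then NaBH4 (1.0 equiv), 0 °C
Reagents that add atoms: none
Why: C7a is α to the aldehyde, so base-mediated enolisation should equilibrate 8 to epimer 9, in which the formyl group is trans to both the isopropenyl group on C3a and the methyl on C1, and reprotonation of the enolate is expected to outrun E1cB loss of hydroxide at 0 °C; carbonyl reduction with NaBH4 then removes the enolisable group and fixes C7a.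

Step 7
Reactants: 10 (1S,2S,3S)-2-(hydroxymethyl)-1-methyl-3-(prop-1-en-2-yl)cyclopentan-1-ol
Product: 11 (1S,2R,3S)-2-(iodomethyl)-1-methyl-3-(prop-1-en-2-yl)cyclopentan-1-ol
Conditions: I2 (1.2 equiv), PPh3 (1.2 equiv), imidazole (2.5 equiv), CH2Cl2, 0 °C → rt
Reagents that add atoms: iodine, II
Why: Appel iodination; only the primary alkoxyphosphonium ion can be displaced by iodide in an SN2 reaction, so the tertiary C1 hydroxyl should remain free and no stereocentre is touched.

Step 8
Reactants: 11 (1S,2R,3S)-2-(iodomethyl)-1-methyl-3-(prop-1-en-2-yl)cyclopentan-1-ol; 12 dimethyl malonate
Product: 13 dimethyl 2-{[(1R,2S,5S)-2-hydroxy-2-methyl-5-(prop-1-en-2-yl)cyclopentyl]methyl}malonate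
Conditions: NaH (1.8 equiv), 12 (2.0 equiv), DMF, 0 °C; then 11, 60 °C
Reagents that add atoms: none
Why: Malonic ester alkylation (SN2 at the primary iodide, forming C6–C7); the excess of 12 over base suppresses dialkylation, and the malonate anion is too weak a base to deprotonate the tertiary alcohol, which should prevent oxetane formation or fragmentation.

Step 9
Reactants: 13 dimethyl 2-{[(1R,2S,5S)-2-hydroxy-2-methyl-5-(prop-1-en-2-yl)cyclopentyl]methyl}malonate
Product: 14 bridged lactone methyl ester (trans-hydrindane with 1β-hydroxy-1α-methyl and 4β-methyl groups, a C4α–O–C(=O)–C6α lactone bridge and a 6β-CO2Me group; indane locants, 1S,3aS,4R,6R,7aR)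
Conditions: Mn(OAc)3·2H2O (2.2 equiv), AcOH (degassed), 70 °C
Reagents that add atoms: none
Why: Oxidative radical cyclisation with trivalent manganese: the malonyl radical at C6 adds 6-endo to the terminal carbon C5 of the 1,1-disubstituted alkene through a chair transition state (forming C5–C6 and the trans-fused ring B), a second equivalent oxidises the tertiary C4 radical to the cation, and the carbonyl oxygen of the ester that is axial on C6 captures it with loss of its methyl group; only the α (axial) ester can reach C4 in the trans-hydrindane chair, so the C4–O bond forms on the α face and C4 and C6 are both dictated by the ring fusion.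

Step 10
Reactants: 14 bridged lactone methyl ester; 15 6-methylheptane-2,4-dione
Product: 17 des-prenyl spiro acyl-trione (C2'-unsubstituted analogue of 19), via open-chain triketo ester 16 (not isolated)
Conditions: 15 (3.2 equiv), LiN(i-Pr)2 (6.4 equiv, commercial solution), THF, −78 → 0 °C; add 14, −78 °C → rt, then 50 °C; aq. HCl
Reagents that add atoms: none
Why: Acylation of a 1,3-diketone dianion at its terminal carbon followed by intramolecular Claisen (Dieckmann-type) condensation: the terminal carbanion should attack the lactone carbonyl, the more electrophilic of the two acyl groups as a bridged γ-lactone, releasing the C4 alkoxide and giving 16 (C1'–C2' bond), and the central diketone carbon then closes ring A onto the methyl ester (C4'–C5' bond, 6-exo-trig), driven by formation of the stabilised acyl-trione anion; because the α lactone carbonyl becomes C1' and the β ester carbonyl becomes C5', C6 acquires the configuration of the target; the excess dianion absorbs the C1 hydroxyl proton and the acidic protons of 16.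

Step 11
Reactants: 17 des-prenyl spiro acyl-trione; 18 1-bromo-3-methylbut-2-ene (prenyl bromide)
Product: 19 target CNP0198642.4
Conditions: 18 (2.3 equiv), NaOMe (3.1 equiv), MeOH, 0 °C → rt; aq. HCl
Reagents that add atoms: none
Why: Double C-alkylation of the free ring methylene of a cyclic acyl-trione, the reaction type by which acylphloroglucinol-derived triones are converted into their gem-dialkyl derivatives: the first equivalent of base removes the acidic enol proton, further base generates the dianion whose most nucleophilic site is C2' between C1' and C3', and the protic solvent should favour C- over O-alkylation; the tertiary alcohols do not react and no stereocentre is touched.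

## Compound list

1 | (S)-(−)-limonene | CC1=CC[C@H](CC1)C(C)=C | starting material
2 | (4S)-limonene 1,2-oxide (cis/trans epoxide mixture) | CC12OC1C[C@H](CC2)C(C)=C | intermediate
3 | (4S)-1-methyl-4-(prop-1-en-2-yl)cyclohexane-1,2-diol (anti-opening diol; C1 and C2 configuration immaterial) | CC1(O)CC[C@@H](CC1O)C(C)=C | intermediate (not isolated)
4 | (3S)-6-oxo-3-(prop-1-en-2-yl)heptanal | O=CC[C@H](CCC(C)=O)C(C)=C | intermediate
5 | (5S)-2-hydroxy-2-methyl-5-(prop-1-en-2-yl)cyclopentane-1-carbaldehyde, aldol adduct (mixture at C1 and C2) | O=CC1C(C)(O)CC[C@@H]1C(C)=C | intermediate (not isolated)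
6 | (5R)-2-methyl-5-(prop-1-en-2-yl)cyclopent-1-ene-1-carbaldehyde | O=CC1=C(C)CC[C@@H]1C(C)=C | intermediate
7 | (1R,2R,5S)-5-methyl-2-(prop-1-en-2-yl)-6-oxabicyclo[3.1.0]hexane-1-carbaldehyde | O=C[C@]1(O2)[C@]2(C)CC[C@@H]1C(C)=C | intermediate
8 | (2S,5S)-2-hydroxy-2-methyl-5-(prop-1-en-2-yl)cyclopentane-1-carbaldehyde (epimers at C1 of the cyclopentane, i.e. C7a) | O=CC1[C@@](C)(O)CC[C@@H]1C(C)=C | intermediate
9 | (1R,2S,5S)-2-hydroxy-2-methyl-5-(prop-1-en-2-yl)cyclopentane-1-carbaldehyde | O=C[C@H]1[C@@](C)(O)CC[C@@H]1C(C)=C | intermediate (not isolated)
10 | (1S,2S,3S)-2-(hydroxymethyl)-1-methyl-3-(prop-1-en-2-yl)cyclopentan-1-ol | OC[C@H]1[C@@](C)(O)CC[C@@H]1C(C)=C | intermediate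
11 | (1S,2R,3S)-2-(iodomethyl)-1-methyl-3-(prop-1-en-2-yl)cyclopentan-1-ol | IC[C@H]1[C@@](C)(O)CC[C@@H]1C(C)=C | intermediate
12 | dimethyl malonate | COC(=O)CC(=O)OC | starting material
13 | dimethyl 2-{[(1R,2S,5S)-2-hydroxy-2-methyl-5-(prop-1-en-2-yl)cyclopentyl]methyl}malonate | COC(=O)C(C(=O)OC)C[C@H]1[C@@](C)(O)CC[C@@H]1C(C)=C | intermediate
14 | bridged lactone methyl ester (indane locants 1S,3aS,4R,6R,7aR; C4α–O–C(=O)–C6α lactone, 6β-CO2Me) | COC(=O)[C@]12C[C@@H]3[C@H](CC[C@]3(C)O)[C@@](C)(C2)OC1=O | intermediate
15 | 6-methylheptane-2,4-dione | CC(=O)CC(=O)CC(C)C | starting material
16 | methyl (1S,3aS,4R,6S,7aR)-1,4-dihydroxy-1,4-dimethyl-6-(7-methyl-3,5-dioxooctanoyl)octahydro-1H-indene-6-carboxylate (acyl group α, ester β) | COC(=O)[C@@]1(C(=O)CC(=O)CC(=O)CC(C)C)C[C@@H]2[C@H](CC[C@]2(C)O)[C@](C)(O)C1 | intermediate (not isolated)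
17 | des-prenyl spiro acyl-trione (19 with CH2 at C2'; hydrindane 1S,3aS,4R,6S,7aR) | C1C(=O)[C@@]2(C[C@@H]3[C@H](CC[C@]3(C)O)[C@](C)(O)C2)C(=O)C(C(=O)CC(C)C)=C1O | intermediate
18 | 1-bromo-3-methylbut-2-ene (prenyl bromide) | CC(C)=CCBr | starting material
19 | CNP0198642.4 (hydrindane 1S,3aS,4R,6S,7aR; ring A 3'-hydroxy-4'-(3-methylbutanoyl)-2',2'-diprenyl enol trione) | CC(C)=CCC1(CC=C(C)C)C(=O)[C@@]2(C[C@@H]3[C@H](CC[C@]3(C)O)[C@](C)(O)C2)C(=O)C(C(=O)CC(C)C)=C1O | target

## Step count and least certain steps

Total step count: 11. Longest linear sequence: 11 steps (1 → 19); 12, 15 and 18 are purchased and enter at steps 8, 10 and 11.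

**Step 3 (key step).** The most likely failure is closure through a ketone enolate to the acetylcyclopentene isomer, or intermolecular aldol oligomerisation, because general acid–base enolisation of the ketone runs beside enamine formation at reflux. Fallback, from 4 and back at 6: the two events are separated. The aldol addition is run with catalytic pyrrolidine/AcOH at 0 °C and stopped at aldol adduct 5, which is isolated. Compound 5 is then dehydrated by E1cB elimination with DBU in toluene at 60 °C to give 6. No compound outside the list is made (no new compound, F0).

**Step 5.** The most likely failure is over-reduction or pinacol coupling at the formyl group, since an aldehyde also accepts an electron from SmI2 and the cleavage has its firmest footing with ketones and esters. Fallback, from 7 and back at 10: the C–O cleavage is moved to the ester oxidation level. Oxidation of 7 with NaClO2/NaH2PO4/2-methylbut-2-ene (Pinnick) gives the epoxy acid F1, and TMSCHN2 in MeOH gives the epoxy methyl ester F2. SmI2 with HMPA and 2-(dimethylamino)ethanol in THF, followed by NaOMe/MeOH to equilibrate C7a, gives the trans β-hydroxy ester F3. LiAlH4 in THF then reduces F3 to 10.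

**Step 6.** The most likely failure is E1cB loss of the tertiary hydroxyl (back to 6) or retro-aldol opening of ring C (back to 4) competing with the wanted epimerisation, because 8 is an aldol. Both by-products are compounds of the route and can be recycled, but material and the C1 configuration are lost. Fallback, from 8 and back at 10: the hydroxyl is capped so that no alkoxide can form, which shuts off the retro-aldol path, and the equilibration is moved to aprotic conditions with a catalytic amidine base, under which a tertiary silyloxy group is not readily expelled. N-(Trimethylsilyl)imidazole followed by DBU (cat.) in CH2Cl2 at 0 °C in the same flask gives the trans β-silyloxy aldehyde F4. NaBH4 in MeOH gives the silyloxy alcohol F5, and citric acid in THF/H2O removes the silyl group to give 10.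

**Step 9.** The most likely failures are 5-exo closure, loss of a proton from or acetate capture of the C4 cation in place of lactonisation, and acid-promoted loss of the C1 hydroxyl in hot AcOH, because the radical, the cation and the tertiary alcohol each have competing exits. Fallback, from 13 and back at 14: ring B is closed by ionic chemistry. Ene-type allylic chlorination (NCS, PhSeCl cat., CH2Cl2) gives the allylic chloride F6, with chlorine on C5. NaH (1.0 equiv) in THF closes ring B by 6-exo-tet malonate alkylation to the methylidene diester F7. I2 in MeCN effects iodolactonisation through the axial ester, with loss of methyl iodide, to the iodomethyl lactone F8. Bu3SnH/AIBN in toluene at 80 °C removes the iodine to give 14.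

**Step 10.** The most likely failure is attack of the dianion on the methyl ester before the lactone, which after ring closure would give the C6 epimer. A second possibility is stalling at 16 or O-acylation to a pyranone. Both arise because the two acyl groups sit on the same hindered carbon. Fallback, from 14 and back at 17: the two acyl groups are assigned by separate operations. LiOH in THF/H2O followed by acidification gives the lactone acid F9, in which only the α carboxyl can re-lactonise, so the free acid is necessarily the β one. 1,1'-Carbonyldiimidazole in THF, which leaves the tertiary C1 hydroxyl alone, gives the acyl imidazolide F10. C-Acylation of the magnesium enolate of 15 (MgCl2, Et3N, MeCN) at its central carbon gives the lactone triketone F11. Excess LiN(i-Pr)2 in THF deprotonates the acetyl methyl, which opens the lactone intramolecularly (6-exo-trig) to give 17.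

**Step 11.** The most likely failure is O-prenylation of the enolate oxygens or a stalled second alkylation at the now tertiary C2', because the ambident dianion meets a reactive allylic bromide. Fallback, from 17 and back at 19: the C–C bonds are made through a π-allyl complex of palladium (Tsuji–Trost), in which O-allylation is reversible and C-allylation is not. Pd(PPh3)4 (zerovalent palladium) with 2-methylbut-3-en-2-yl methyl carbonate in THF at rt gives the mono-prenyl compound F12, and with further carbonate gives 19. Attack at the unsubstituted allyl terminus gives the linear prenyl group.

## Further compounds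

F0 | step 3 | none | none
F1 | step 5 | (1R,2R,5S)-5-methyl-2-(prop-1-en-2-yl)-6-oxabicyclo[3.1.0]hexane-1-carboxylic acid | OC(=O)[C@]1(O2)[C@]2(C)CC[C@@H]1C(C)=C
F2 | step 5 | methyl (1R,2R,5S)-5-methyl-2-(prop-1-en-2-yl)-6-oxabicyclo[3.1.0]hexane-1-carboxylate | COC(=O)[C@]1(O2)[C@]2(C)CC[C@@H]1C(C)=C
F3 | step 5 | methyl (1R,2S,5S)-2-hydroxy-2-methyl-5-(prop-1-en-2-yl)cyclopentane-1-carboxylate (ester trans to isopropenyl, cis to OH) | COC(=O)[C@H]1[C@@](C)(O)CC[C@@H]1C(C)=C
F4 | step 6 | 2-methyl-5-(prop-1-en-2-yl)-2-(trimethylsilyloxy)cyclopentane-1-carbaldehyde (formyl trans to isopropenyl) | O=C[C@H]1[C@@](C)(O[Si](C)(C)C)CC[C@@H]1C(C)=C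
F5 | step 6 | [2-methyl-5-(prop-1-en-2-yl)-2-(trimethylsilyloxy)cyclopentyl]methanol | OC[C@H]1[C@@](C)(O[Si](C)(C)C)CC[C@@H]1C(C)=C
F6 | step 9 | dimethyl 2-{[5-(3-chloroprop-1-en-2-yl)-2-hydroxy-2-methylcyclopentyl]methyl}malonate | COC(=O)C(C(=O)OC)C[C@H]1[C@@](C)(O)CC[C@@H]1C(=C)CCl
F7 | step 9 | dimethyl 1-hydroxy-1-methyl-4-methylideneoctahydro-6H-indene-6,6-dicarboxylate (trans-fused) | COC(=O)C1(C(=O)OC)C[C@@H]2[C@H](CC[C@]2(C)O)C(=C)C1
F8 | step 9 | iodomethyl analogue of 14 (CH2I in place of the C4 methyl) | COC(=O)[C@]12C[C@@H]3[C@H](CC[C@]3(C)O)[C@@](CI)(C2)OC1=O
F9 | step 10 | lactone acid (14 with CO2H in place of CO2Me) | OC(=O)[C@]12C[C@@H]3[C@H](CC[C@]3(C)O)[C@@](C)(C2)OC1=O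
F10 | step 10 | lactone acyl imidazolide (imidazol-1-ylcarbonyl group in place of the CO2H of the lactone acid) | O=C(n1ccnc1)[C@]12C[C@@H]3[C@H](CC[C@]3(C)O)[C@@](C)(C2)OC1=O
F11 | step 10 | lactone triketone (central carbon of 15 acylated by the C6 β-carbonyl) | CC(=O)C(C(=O)CC(C)C)C(=O)[C@]12C[C@@H]3[C@H](CC[C@]3(C)O)[C@@](C)(C2)OC1=O
F12 | step 11 | mono-prenyl compound (one prenyl group on C2', mixture at C2') | CC(C)=CCC1C(=O)[C@@]2(C[C@@H]3[C@H](CC[C@]3(C)O)[C@](C)(O)C2)C(=O)C(C(=O)CC(C)C)=C1O
A1 | alternative 1 | des-prenyl spiro acyl-trione | C1C(=O)[C@@]2(C[C@@H]3[C@H](CC[C@]3(C)O)[C@](C)(O)C2)C(=O)C(C(=O)CC(C)C)=C1O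
A2 | alternative 1 | bridged lactone methyl ester | COC(=O)[C@]12C[C@@H]3[C@H](CC[C@]3(C)O)[C@@](C)(C2)OC1=O
A3 | alternative 1 | 6-methylheptane-2,4-dione | CC(=O)CC(=O)CC(C)C
A4 | alternative 2 | bicyclic enone diester (Pauson–Khand adduct) | COC(=O)C1(C(=O)OC)CC2=C(C)C(=O)C[C@@H]2[C@](C)(O[Si](CC)(CC)CC)C1
A5 | alternative 2 | dimethyl 2-(but-2-yn-1-yl)-2-[2-methyl-2-(triethylsilyloxy)but-3-en-1-yl]malonate | COC(=O)C(CC#CC)(C[C@@](C)(O[Si](CC)(CC)CC)C=C)C(=O)OC
A6 | alternative 2 | octacarbonyldicobalt, Co2(CO)8 | [Co].[Co].[C-]#[O+].[C-]#[O+].[C-]#[O+].[C-]#[O+].[C-]#[O+].[C-]#[O+].[C-]#[O+].[C-]#[O+]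
A7 | alternative 3 | dimethyl 2-{[trans-2-oxo-5-(prop-1-en-2-yl)cyclopentyl]methyl}malonate | COC(=O)C(C(=O)OC)C[C@@H]1[C@H](CCC1=O)C(C)=C
A8 | alternative 3 | cyclopent-2-en-1-one | O=C1C=CCC1
A9 | alternative 3 | isopropenylmagnesium bromide | CC(=C)[Mg]Br
A10 | alternative 3 | dimethyl methylidenemalonate | COC(=O)C(=C)C(=O)OC
A11 | alternative 3 | copper bromide–dimethyl sulfide complex, CuBr·SMe2 | CSC.[Cu]Br
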